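**Strategy.** The ten-membered carbocycle is closed last, at C7–C8 (germacrane numbering: C7 is the β-carbon of the butenolide, C8 the carbinol carbon that carries the methacrylate). Because C8 is an allylic carbinol on an sp2 carbon of the five-membered lactone ring, this bond is the retron of a vinyl-metal addition to an aldehyde. An intramolecular Nozaki–Hiyama–Kishi reaction of a seco β-iodobutenolide aldehyde forms the ring and the C8 stereocentre in one operation. The precursor is assembled from a lactic-acid-derived quaternary acetate (C10), a Claisen rearrangement (E-C4=C5) and an allenoate iodolactonisation (C6, vinyl iodide).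

Key step: step 15

Remark on numbering: C1 ketone, C4=C5 alkene, C6 lactone carbinol, C7=C11 butenolide alkene, C8 methacrylate carbinol, C10 quaternary acetate, C12 lactone carbonyl, C13 acetoxymethyl carbon.

Assumption: the ProPhenol antipode that delivers the alkynyl group to the Re face of enal 17 is written as (R,R); should the first run show the opposite sense, the equally available (S,S)-ligand is used.

**Route**

Step 1
Reactants: 1 (S)-lactic acid
Product: 2 (2S,5S)-2-tert-butyl-5-methyl-1,3-dioxolan-4-one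
Conditions: pivalaldehyde, TsOH·H2O (cat.), H2SO4 (cat.), pentane, reflux, Dean–Stark; cis isomer crystallised
Reagents that add atoms: pivalaldehyde, CC(C)(C)C=O
Why: Seebach acetalisation of an α-hydroxy acid should give the cis acetal as the thermodynamic product, storing the lactate configuration in the new acetal centre.

Step 2
Reactants: 2 (2S,5S)-2-tert-butyl-5-methyl-1,3-dioxolan-4-one; 3 allyl bromide
Product: 5 (2S,5R)-2-tert-butyl-5-methyl-5-(prop-2-en-1-yl)-1,3-dioxolan-4-one, via lithium enolate 4 (not isolated)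
Conditions: LiN(i-Pr)2, THF, −78 °C; then 3, −78 → −30 °C
Reagents that add atoms: none
Why: Seebach self-regeneration of stereocentres: the enolate should be alkylated anti to the tert-butyl group, so allyl replaces the lactate hydrogen with retention and sets C10 as R.

Step 3
Reactants: 5 (2S,5R)-2-tert-butyl-5-methyl-5-(prop-2-en-1-yl)-1,3-dioxolan-4-one
Product: 7 2-[(2S,4R)-2-tert-butyl-4-methyl-5-oxo-1,3-dioxolan-4-yl]acetaldehyde, via ozonide 6 (not isolated)
Conditions: O3, CH2Cl2, −78 °C; then Me2S, −78 → 20 °C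
Reagents that add atoms: ozone, [O-][O+]=O
Why: ozonolysis with reductive work-up should cleave the only alkene to the C8 aldehyde and leave the acylal ring and the quaternary centre untouched.

Step 4
Reactants: 7 2-[(2S,4R)-2-tert-butyl-4-methyl-5-oxo-1,3-dioxolan-4-yl]acetaldehyde
Product: 8 (2S,5R)-2-tert-butyl-5-(2,2-dimethoxyethyl)-5-methyl-1,3-dioxolan-4-one
Conditions: MeOSiMe3 (2.5 equiv), Me3SiOTf (2 mol %), CH2Cl2, −78 °C; pyridine quench
Reagents that add atoms: methoxytrimethylsilane, CO[Si](C)(C)C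
Why: Noyori aprotic acetalisation should mask C8 as the dimethyl acetal without the protic acid or methanol that would open the dioxolanone.

Step 5
Reactants: 9 isopropenylmagnesium bromide; 10 2,2-dimethoxyacetaldehyde (dried commercial solution in tert-butyl methyl ether)
Product: 11 rac-1,1-dimethoxy-3-methylbut-3-en-2-ol
Conditions: THF, −78 → 0 °C; aq. NH4Cl
Reagents that add atoms: none
Why: Grignard 1,2-addition to the aldehyde; the racemate suffices because this carbinol centre is destroyed in step 7.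

Step 6
Reactants: 8 (2S,5R)-2-tert-butyl-5-(2,2-dimethoxyethyl)-5-methyl-1,3-dioxolan-4-one; 11 rac-1,1-dimethoxy-3-methylbut-3-en-2-ol
Product: 13 1,1-dimethoxy-3-methylbut-3-en-2-yl (2R)-4,4-dimethoxy-2-methyl-2-(trimethylsilyloxy)butanoate (both epimers at the allylic carbon), via lithium alkoxide 12 (not isolated)
Conditions: 11 (1.3 equiv), n-BuLi (1.25 equiv), THF, −78 °C; then 8, −78 → 20 °C; then Me3SiCl, 0 °C
Reagents that add atoms: chlorotrimethylsilane, C[Si](C)(C)Cl
Why: alkoxide transesterification of the activated acylal ester should open the dioxolanone with loss of pivalaldehyde, and the liberated tertiary alkoxide is silylated in the same flask without touching C10.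

Step 7
Reactants: 13 1,1-dimethoxy-3-methylbut-3-en-2-yl (2R)-4,4-dimethoxy-2-methyl-2-(trimethylsilyloxy)butanoate
Product: 16 (2E,7R)-7-hydroxy-9,9-dimethoxy-3,7-dimethyl-6-oxonon-2-enal, via enol ether 14 (not isolated), via silyl ketone 15 (not isolated)
Conditions: Cp2TiMe2 (3 equiv), toluene, 70 °C, dark; then 110 °C; then 0.5 M aq. HCl/THF (1:4), 0 °C
Reagents that add atoms: dimethyltitanocene, C[Ti](C)(C1C=CC=C1)C1C=CC=C1; water, O
Why: Petasis methylenation should give a 2-substituted allyl vinyl ether whose Claisen rearrangement (chair transition state, dimethoxymethyl group equatorial) forms C2–C3 and the E-C4=C5 alkene from both epimers, after which dilute acid cleaves the tertiary silyl ether and the far more labile allylic acetal while the saturated C8 acetal survives.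

Step 8
Reactants: 16 (2E,7R)-7-hydroxy-9,9-dimethoxy-3,7-dimethyl-6-oxonon-2-enal
Product: 17 (3R,7E)-1,1-dimethoxy-3,7-dimethyl-4,9-dioxonon-7-en-3-yl acetate
Conditions: Ac2O, DMAP, Et3N, CH2Cl2, 25 °C
Reagents that add atoms: acetic anhydride, CC(=O)OC(C)=O
Why: DMAP-catalysed acylation of the tertiary α-ketol should install the C10 acetate before any base-sensitive lactone is present.

Step 9
Reactants: 17 (3R,7E)-1,1-dimethoxy-3,7-dimethyl-4,9-dioxonon-7-en-3-yl acetate; 18 tert-butyldimethyl(prop-2-yn-1-yloxy)silane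
Product: 20 (3R,7E,9S)-12-(tert-butyldimethylsilyloxy)-9-hydroxy-1,1-dimethoxy-3,7-dimethyl-4-oxododec-7-en-10-yn-3-yl acetate, via alkynylzinc 19 (not isolated)
Conditions: 18 (3 equiv), Me2Zn (3 equiv), (R,R)-ProPhenol (20 mol %), Ph3PO (40 mol %), toluene, 0 °C; then 17, 4 °C; aq. NH4Cl
Reagents that add atoms: none
Why: Trost zinc–ProPhenol asymmetric alkynylation of an enal should deliver the alkynyl group to the Re face of the aldehyde (6S, catalyst control) while the alkynylzinc leaves the hindered ketone, the acetate and the acetal alone.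

Step 10
Reactants: 20 (3R,7E,9S)-12-(tert-butyldimethylsilyloxy)-9-hydroxy-1,1-dimethoxy-3,7-dimethyl-4-oxododec-7-en-10-yn-3-yl acetate
Product: 21 (3R,7E,9S)-12-(tert-butyldimethylsilyloxy)-1,1-dimethoxy-9-(methoxycarbonyloxy)-3,7-dimethyl-4-oxododec-7-en-10-yn-3-yl acetate
Conditions: ClCO2Me, pyridine, DMAP (cat.), CH2Cl2, 0 °C
Reagents that add atoms: methyl chloroformate, COC(=O)Cl
Why: O-acylation of the secondary propargylic alcohol with retention should provide the carbonate leaving group for palladium.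

Step 11
Reactants: 21 (3R,7E,9S)-12-(tert-butyldimethylsilyloxy)-1,1-dimethoxy-9-(methoxycarbonyloxy)-3,7-dimethyl-4-oxododec-7-en-10-yn-3-yl acetate
Product: 22 methyl (aR,5E,10R)-10-acetoxy-2-[(tert-butyldimethylsilyloxy)methyl]-12,12-dimethoxy-6,10-dimethyl-9-oxododeca-2,3,5-trienoate
Conditions: Pd2(dba)3 (2.5 mol %), PPh3 (20 mol %), CO (1 atm), THF/MeOH (4:1), 25 °C
Reagents that add atoms: carbon monoxide, [C-]#[O+]; methanol, CO
Why: Tsuji–Marshall carbonylation of a propargylic carbonate (anti SN2′ oxidative addition of zerovalent palladium, CO insertion with retention, methanolysis) should give the allenoate and translate the 6S centre into the aR axis.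

Step 12
Reactants: 22 methyl (aR,5E,10R)-10-acetoxy-2-[(tert-butyldimethylsilyloxy)methyl]-12,12-dimethoxy-6,10-dimethyl-9-oxododeca-2,3,5-trienoate
Product: 23 (3R,7E)-8-[(2R)-4-[(tert-butyldimethylsilyloxy)methyl]-3-iodo-5-oxo-2,5-dihydrofuran-2-yl]-1,1-dimethoxy-3,7-dimethyl-4-oxooct-7-en-3-yl acetate
Conditions: I2 (2.5 equiv), MeCN, 0 → 20 °C, dark; aq. Na2S2O3
Reagents that add atoms: iodine, II
Why: Ma-type iodolactonisation of a 2,3-allenoate: iodonium attack at the central allene carbon C7, anti to the ester oxygen that closes onto C6, should transfer the axis to C6 (R, net inversion relative to 20) and leave the vinyl iodide needed for ring closure.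

Step 13
Reactants: 23 (3R,7E)-8-[(2R)-4-[(tert-butyldimethylsilyloxy)methyl]-3-iodo-5-oxo-2,5-dihydrofuran-2-yl]-1,1-dimethoxy-3,7-dimethyl-4-oxooct-7-en-3-yl acetate
Product: 24 (3R,7E)-8-[(2R)-4-(hydroxymethyl)-3-iodo-5-oxo-2,5-dihydrofuran-2-yl]-3,7-dimethyl-1,4-dioxooct-7-en-3-yl acetate
Conditions: 48% aq. HF, MeCN, 0 → 20 °C
Reagents that add atoms: water, O
Why: aqueous acid should remove the primary silyl ether and hydrolyse the dimethyl acetal in one operation, conditions that the acetate, lactone and vinyl iodide tolerate.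

Step 14
Reactants: 24 (3R,7E)-8-[(2R)-4-(hydroxymethyl)-3-iodo-5-oxo-2,5-dihydrofuran-2-yl]-3,7-dimethyl-1,4-dioxooct-7-en-3-yl acetate
Product: 25 (3R,7E)-8-[(2R)-4-(acetoxymethyl)-3-iodo-5-oxo-2,5-dihydrofuran-2-yl]-3,7-dimethyl-1,4-dioxooct-7-en-3-yl acetate
Conditions: Ac2O (1.2 equiv), pyridine, CH2Cl2, 0 °C
Reagents that add atoms: acetic anhydride, CC(=O)OC(C)=O
Why: acetylation of the only hydroxyl group (primary, allylic) under weakly basic conditions should avoid β-elimination of the C10 acetate from the aldehyde.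

Step 15
Reactants: 25 (3R,7E)-8-[(2R)-4-(acetoxymethyl)-3-iodo-5-oxo-2,5-dihydrofuran-2-yl]-3,7-dimethyl-1,4-dioxooct-7-en-3-yl acetate
Product: 27 (4E,6R,8S,10R)-10,13-diacetoxy-8-hydroxy-1-oxogermacra-4,7(11)-dien-6,12-olide, via alkenylchromium 26 (not isolated)
Conditions: CrCl2 (15 equiv), NiCl2 (0.15 equiv), degassed DMSO/THF (3:1), 25 °C, slow addition of 25 to 2 mM; aq. potassium serinate work-up
Reagents that add atoms: none
Why: Zerovalent nickel, formed from NiCl2 by divalent chromium, inserts into the C7–I bond of the β-iodobutenolide and transmetallates to trivalent chromium; the alkenylchromium 26 adds to the C8 aldehyde and work-up frees the alcohol. The closest known reaction type is the intramolecular Nozaki–Hiyama–Kishi macrocyclisation of alkenyl iodides onto aldehydes used for medium and large carbocycles. The ten-membered carbocycle closes in a 10-exo-trig mode, C7 attacking the exocyclic carbonyl carbon C8. The new C8 centre is under substrate control: C6 (R) fixes the lactone face from which the C5 arm leaves, A1,3 strain with the C13 acetoxymethyl group should hold C8–H in the lactone plane, and the least strained closure is expected to have C9 leaving on the face opposite C5, which corresponds to 8S; this prediction is the least secure element of the step. The step needs chemoselectivity for the aldehyde over the C1 ketone and the esters, which organochromium reagents provide and which the E-C4=C5 alkene reinforces because attack on C1 would require a trans-cycloheptene, and it needs ring closure over oligomerisation, which high dilution secures.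

Step 16
Reactants: 27 (4E,6R,8S,10R)-10,13-diacetoxy-8-hydroxy-1-oxogermacra-4,7(11)-dien-6,12-olide
Product: 28 CNP0115165.1
Conditions: methacrylic anhydride, DMAP (0.2 equiv), i-Pr2NEt, CH2Cl2, 0 °C
Reagents that add atoms: methacrylic anhydride, C=C(C)C(=O)OC(=O)C(C)=C
Why: Steglich-type acylation of the secondary allylic alcohol with retention at C8 should complete the target, and short contact with a hindered base limits epimerisation at C6.

**Compound list**

1 | (S)-lactic acid | C[C@H](O)C(=O)O | starting material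
2 | (2S,5S)-2-tert-butyl-5-methyl-1,3-dioxolan-4-one | C[C@@H]1O[C@H](C(C)(C)C)OC1=O | intermediate
3 | allyl bromide | C=CCBr | starting material
4 | lithium (2S)-2-tert-butyl-5-methyl-1,3-dioxol-4-olate | CC1=C([O-])O[C@@H](C(C)(C)C)O1.[Li+] | intermediate
5 | (2S,5R)-2-tert-butyl-5-methyl-5-(prop-2-en-1-yl)-1,3-dioxolan-4-one | C=CC[C@@]1(C)O[C@H](C(C)(C)C)OC1=O | intermediate
6 | (2S,5R)-2-tert-butyl-5-methyl-5-(1,2,4-trioxolan-3-ylmethyl)-1,3-dioxolan-4-one (epimers at the trioxolane carbon) | C1OC(C[C@@]2(C)O[C@H](C(C)(C)C)OC2=O)OO1 | intermediate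
7 | 2-[(2S,4R)-2-tert-butyl-4-methyl-5-oxo-1,3-dioxolan-4-yl]acetaldehyde | O=CC[C@@]1(C)O[C@H](C(C)(C)C)OC1=O | intermediate
8 | (2S,5R)-2-tert-butyl-5-(2,2-dimethoxyethyl)-5-methyl-1,3-dioxolan-4-one | COC(OC)C[C@@]1(C)O[C@H](C(C)(C)C)OC1=O | intermediate
9 | isopropenylmagnesium bromide | C=C(C)[Mg]Br | starting material
10 | 2,2-dimethoxyacetaldehyde | COC(OC)C=O | starting material
11 | rac-1,1-dimethoxy-3-methylbut-3-en-2-ol | C=C(C)C(O)C(OC)OC | intermediate
12 | lithium alkoxide of 1,1-dimethoxy-3-methylbut-3-en-2-yl (2R)-2-hydroxy-4,4-dimethoxy-2-methylbutanoate | C=C(C)C(OC(=O)[C@@](C)(CC(OC)OC)[O-])C(OC)OC.[Li+] | intermediate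
13 | 1,1-dimethoxy-3-methylbut-3-en-2-yl (2R)-4,4-dimethoxy-2-methyl-2-(trimethylsilyloxy)butanoate (both epimers at the allylic carbon) | C=C(C)C(OC(=O)[C@@](C)(CC(OC)OC)O[Si](C)(C)C)C(OC)OC | intermediate
14 | (3R)-2-[(1,1-dimethoxy-3-methylbut-3-en-2-yl)oxy]-5,5-dimethoxy-3-methyl-3-(trimethylsilyloxy)pent-1-ene | C=C(C)C(OC(=C)[C@@](C)(CC(OC)OC)O[Si](C)(C)C)C(OC)OC | intermediate
15 | (3R,7E)-1,1,9,9-tetramethoxy-3,7-dimethyl-3-(trimethylsilyloxy)non-7-en-4-one | COC(OC)/C=C(\C)CCC(=O)[C@@](C)(CC(OC)OC)O[Si](C)(C)C | intermediate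
16 | (2E,7R)-7-hydroxy-9,9-dimethoxy-3,7-dimethyl-6-oxonon-2-enal | O=C/C=C(\C)CCC(=O)[C@](C)(O)CC(OC)OC | intermediate
17 | (3R,7E)-1,1-dimethoxy-3,7-dimethyl-4,9-dioxonon-7-en-3-yl acetate | O=C/C=C(\C)CCC(=O)[C@](C)(OC(C)=O)CC(OC)OC | intermediate
18 | tert-butyldimethyl(prop-2-yn-1-yloxy)silane | C#CCO[Si](C)(C)C(C)(C)C | starting material
19 | methyl[3-(tert-butyldimethylsilyloxy)prop-1-yn-1-yl]zinc | C[Zn]C#CCO[Si](C)(C)C(C)(C)C | intermediate
20 | (3R,7E,9S)-12-(tert-butyldimethylsilyloxy)-9-hydroxy-1,1-dimethoxy-3,7-dimethyl-4-oxododec-7-en-10-yn-3-yl acetate | CC(C)(C)[Si](C)(C)OCC#C[C@@H](O)/C=C(\C)CCC(=O)[C@](C)(OC(C)=O)CC(OC)OC | intermediate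
21 | (3R,7E,9S)-12-(tert-butyldimethylsilyloxy)-1,1-dimethoxy-9-(methoxycarbonyloxy)-3,7-dimethyl-4-oxododec-7-en-10-yn-3-yl acetate | CC(C)(C)[Si](C)(C)OCC#C[C@@H](OC(=O)OC)/C=C(\C)CCC(=O)[C@](C)(OC(C)=O)CC(OC)OC | intermediate
22 | methyl (aR,5E,10R)-10-acetoxy-2-[(tert-butyldimethylsilyloxy)methyl]-12,12-dimethoxy-6,10-dimethyl-9-oxododeca-2,3,5-trienoate | COC(=O)C(CO[Si](C)(C)C(C)(C)C)=[C@]=C([H])/C=C(\C)CCC(=O)[C@](C)(OC(C)=O)CC(OC)OC | intermediate
23 | (3R,7E)-8-[(2R)-4-[(tert-butyldimethylsilyloxy)methyl]-3-iodo-5-oxo-2,5-dihydrofuran-2-yl]-1,1-dimethoxy-3,7-dimethyl-4-oxooct-7-en-3-yl acetate | CC(C)(C)[Si](C)(C)OCC1=C(I)[C@@H](/C=C(\C)CCC(=O)[C@](C)(OC(C)=O)CC(OC)OC)OC1=O | intermediate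
24 | (3R,7E)-8-[(2R)-4-(hydroxymethyl)-3-iodo-5-oxo-2,5-dihydrofuran-2-yl]-3,7-dimethyl-1,4-dioxooct-7-en-3-yl acetate | OCC1=C(I)[C@@H](/C=C(\C)CCC(=O)[C@](C)(OC(C)=O)CC=O)OC1=O | intermediate
25 | (3R,7E)-8-[(2R)-4-(acetoxymethyl)-3-iodo-5-oxo-2,5-dihydrofuran-2-yl]-3,7-dimethyl-1,4-dioxooct-7-en-3-yl acetate | CC(=O)OCC1=C(I)[C@@H](/C=C(\C)CCC(=O)[C@](C)(OC(C)=O)CC=O)OC1=O | intermediate
26 | trivalent alkenylchromium dichloride derived from 25 (chromium on C7) | CC(=O)OCC1=C([Cr](Cl)Cl)[C@@H](/C=C(\C)CCC(=O)[C@](C)(OC(C)=O)CC=O)OC1=O | intermediate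
27 | (4E,6R,8S,10R)-10,13-diacetoxy-8-hydroxy-1-oxogermacra-4,7(11)-dien-6,12-olide | O[C@H]1C[C@@](C)(OC(C)=O)C(=O)CC/C(C)=C/[C@H]2OC(=O)C(COC(C)=O)=C12 | intermediate
28 | CNP0115165.1, (4E,6R,8S,10R)-10,13-diacetoxy-8-(methacryloyloxy)-1-oxogermacra-4,7(11)-dien-6,12-olide | C=C(C)C(=O)O[C@H]1C[C@@](C)(OC(C)=O)C(=O)CC/C(C)=C/[C@H]2OC(=O)C(COC(C)=O)=C12 | target

**Step count.** Total: 16 steps. Longest linear sequence: 15 steps (steps 1–4 and 6–16; step 5 is a one-step branch).

**Steps most likely to fail**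

Step 15. Hydrodeiodination, oligomerisation or β-elimination of the lactone carboxylate from the alkenylchromium may outrun ten-membered ring closure, and the aldehyde may be attacked on the wrong face. The same bond would then be closed at the ketone oxidation level, setting out from 25 and returning at 27. Pinnick oxidation (NaClO2, NaH2PO4, 2-methylbut-2-ene) should give carboxylic acid F1. EtSH/EDC should give S-ethyl thioester F2. Me3SnSnMe3 with Pd(PPh3)4 should exchange iodide for tin to give alkenylstannane F3. A Liebeskind–Srogl coupling (Pd2(dba)3, tri(2-furyl)phosphine, univalent copper diphenylphosphinate CuO2PPh2, high dilution) should close the ring to macrocyclic 8-ketone F4. Reduction with (R)-Me-CBS oxazaborolidine and catecholborane then sets C8 under reagent control.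

Step 11. Ionisation of the carbonate, which is both allylic and propargylic, may give π-allyl products, and the stereochemical relay 6S → allene axis → 6R may leak in steps 11 and 12. The C6–O bond would then be kept intact, setting out from 17 and returning at 23. The alkynylation of step 9 with the antipodal ligand should give the 6R carbinol F5. I2 in CH2Cl2 should add anti across the alkyne to give (E)-diiodide F6. Carbonylative lactonisation (PdCl2(PPh3)2, CO, Et3N, THF) of the iodide cis to the carbinol should then give the β-iodobutenolide with retention at C6.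

Step 7. Methylenation of the doubly hindered ester may stall, or the saturated acetal may be lost during the acidic finish. C2 would then come from an acetate carbon, setting out from 8 and 11 and returning at 16. Acetylation of 11 (Ac2O, pyridine) should give allylic acetate F7. Its lithium enolate (LiN(i-Pr)2, THF, −78 °C) should open 8 in a Claisen condensation to β-keto ester F8. Thermal Carroll rearrangement (xylene, 140 °C) with decarboxylation should give hydroxy ketone F9 with the same chair-controlled E-alkene. Mild aqueous acid then unmasks the enal.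

**Further compounds**

F1 | step 15 | (3R,7E)-3-acetoxy-8-[(2R)-4-(acetoxymethyl)-3-iodo-5-oxo-2,5-dihydrofuran-2-yl]-3,7-dimethyl-4-oxooct-7-enoic acid | CC(=O)OCC1=C(I)[C@@H](/C=C(\C)CCC(=O)[C@](C)(OC(C)=O)CC(=O)O)OC1=O
F2 | step 15 | S-ethyl (3R,7E)-3-acetoxy-8-[(2R)-4-(acetoxymethyl)-3-iodo-5-oxo-2,5-dihydrofuran-2-yl]-3,7-dimethyl-4-oxooct-7-enethioate | CC(=O)OCC1=C(I)[C@@H](/C=C(\C)CCC(=O)[C@](C)(OC(C)=O)CC(=O)SCC)OC1=O
F3 | step 15 | S-ethyl (3R,7E)-3-acetoxy-8-[(2R)-4-(acetoxymethyl)-5-oxo-3-(trimethylstannyl)-2,5-dihydrofuran-2-yl]-3,7-dimethyl-4-oxooct-7-enethioate | CC(=O)OCC1=C([Sn](C)(C)C)[C@@H](/C=C(\C)CCC(=O)[C@](C)(OC(C)=O)CC(=O)SCC)OC1=O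
F4 | step 15 | (4E,6R,10R)-10,13-diacetoxy-1,8-dioxogermacra-4,7(11)-dien-6,12-olide | O=C1C[C@@](C)(OC(C)=O)C(=O)CC/C(C)=C/[C@H]2OC(=O)C(COC(C)=O)=C12
F5 | step 11 | (3R,7E,9R)-12-(tert-butyldimethylsilyloxy)-9-hydroxy-1,1-dimethoxy-3,7-dimethyl-4-oxododec-7-en-10-yn-3-yl acetate | CC(C)(C)[Si](C)(C)OCC#C[C@H](O)/C=C(\C)CCC(=O)[C@](C)(OC(C)=O)CC(OC)OC
F6 | step 11 | (3R,7E,9R,10E)-12-(tert-butyldimethylsilyloxy)-9-hydroxy-10,11-diiodo-1,1-dimethoxy-3,7-dimethyl-4-oxododeca-7,10-dien-3-yl acetate | CC(C)(C)[Si](C)(C)OC/C(I)=C(\I)[C@H](O)/C=C(\C)CCC(=O)[C@](C)(OC(C)=O)CC(OC)OC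
F7 | step 7 | rac-1,1-dimethoxy-3-methylbut-3-en-2-yl acetate | C=C(C)C(OC(C)=O)C(OC)OC
F8 | step 7 | 1,1-dimethoxy-3-methylbut-3-en-2-yl (4R)-4-hydroxy-6,6-dimethoxy-4-methyl-3-oxohexanoate | C=C(C)C(OC(=O)CC(=O)[C@@](C)(CC(OC)OC)O)C(OC)OC
F9 | step 7 | (3R,7E)-3-hydroxy-1,1,9,9-tetramethoxy-3,7-dimethylnon-7-en-4-one | COC(OC)/C=C(\C)CCC(=O)[C@@](C)(CC(OC)OC)O
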